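**Plan**

- Cuts: (a) the depside bond between the ester oxygen and C4 of ring B (the 2-methoxybenzoic acid ring), rather than the acyl C–O bond; (b) the ArCH2–C(=O) bond of the 2-oxoheptyl chain in each ring; (c) the C4–B bond of ring B back to C4–H.
- Enabling feature: without its oxygen, ring B is a 1,2,3-trisubstituted arene. C3–H adjoins the C2 methoxy group and C5–H adjoins the C6 side chain, so C4–H is the only unflanked hydrogen and takes the boron. The ring A carbonyl carbon is boxed in by C2–O and C6–CH2, but its carboxylate oxygen is free to bind copper.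
- Forward: both benzene rings are bought and no ring of the target is built. Each ortho-toluate is acylated at its methyl group with a hexanoyl Weinreb amide and ketalised. Ring A is then saponified, ring B is borylated, and copper-mediated O-arylation joins the halves.
- Endgame: dilute acid frees the two ketones while every acidic oxygen is still blocked. One neutral hydrogenolysis then removes two benzyl ethers and a 3,5-dimethylbenzyl ester, so the free keto acid never meets acid.
- Stereochemistry: the target has no stereocentre and no configured double bond, so nothing needs control.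

Key step: step 10

Assumption: all numbered starting materials are catalogue chemicals, and the target is handled as the open keto acid drawn, which may equilibrate with its cyclic lactol in solution.

**Ring A acid**

Step 1
Reactants: 1 methyl orsellinate (methyl 2,4-dihydroxy-6-methylbenzoate)
Product: 2 methyl 2,4-bis(benzyloxy)-6-methylbenzoate
Conditions: BnBr (2.5 equiv), K2CO3 (3 equiv), DMF, 60 °C
Reagents that add atoms: benzyl bromide, BrCc1ccccc1
Why: Williamson ether synthesis, in which both phenoxides, including the hydrogen-bonded one at C2, should be alkylated in warm DMF while the hindered methyl ester stays intact.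

Step 2
Reactants: 2 methyl 2,4-bis(benzyloxy)-6-methylbenzoate; 3 N-methoxy-N-methylhexanamide
Product: 6 methyl 2,4-bis(benzyloxy)-6-(2-oxoheptyl)benzoate, via benzylic lithium species 4 (not isolated), via tetrahedral lithium adduct 5 (not isolated)
Conditions: LiN(iPr)2 (LDA, 1.3 equiv), THF, −78 °C; 3 (1.3 equiv), −78 → −30 °C; sat. aq NH4Cl
Reagents that add atoms: N-methoxy-N-methylhexanamide 3, CCCCCC(=O)N(C)OC
Why: Lateral lithiation of an ortho-toluate followed by Weinreb ketone synthesis, where the ester acidifies the C6 methyl group, its two ortho substituents hold off self-condensation, and the chelated adduct 5 releases the ketone only on quench so that no second addition occurs.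

Step 3
Reactants: 6 methyl 2,4-bis(benzyloxy)-6-(2-oxoheptyl)benzoate
Product: 7 methyl 2,4-bis(benzyloxy)-6-[(2-pentyl-1,3-dioxolan-2-yl)methyl]benzoate
Conditions: TMSOCH2CH2OTMS (2 equiv), TMSOTf (10 mol %), CH2Cl2, −78 → −20 °C; pyridine, aq NaHCO3
Reagents that add atoms: 1,2-bis(trimethylsilyloxy)ethane, C[Si](C)(C)OCCO[Si](C)(C)C
Why: Noyori ketalisation, whose aprotic low-temperature conditions are driven by formation of the disiloxane and should avoid the hot protic acid that turns such keto esters into isocoumarins by enol lactonisation.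

Step 4
Reactants: 7 methyl 2,4-bis(benzyloxy)-6-[(2-pentyl-1,3-dioxolan-2-yl)methyl]benzoate
Product: 8 2,4-bis(benzyloxy)-6-[(2-pentyl-1,3-dioxolan-2-yl)methyl]benzoic acid
Conditions: KOH (10 equiv), DMSO/H2O, 90 °C; 0 °C, 1 M HCl to pH 5, EtOAc extraction
Reagents that add atoms: potassium hydroxide, [K+].[OH-]
Why: Saponification of a di-ortho-substituted benzoate with poorly solvated hydroxide in aqueous DMSO, conditions to which benzyl ethers and the dioxolane are inert, with a cold and only mildly acidic work-up to spare the ketal.

**Ring B boronic acid**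

Step 5
Reactants: 9 2-methoxy-6-methylbenzoic acid
Product: 10 3,5-dimethylbenzyl 2-methoxy-6-methylbenzoate
Conditions: 3,5-dimethylbenzyl bromide (1.1 equiv), K2CO3 (1.5 equiv), DMF, rt
Reagents that add atoms: 3,5-dimethylbenzyl bromide, BrCc1cc(C)cc(C)c1
Why: SN2 O-alkylation of the carboxylate bypasses the hindered acyl carbon and installs a hydrogenolysable benzyl-type ester whose 1,3,5-trisubstituted ring offers no unflanked C–H to the later borylation.

Step 6
Reactants: 10 3,5-dimethylbenzyl 2-methoxy-6-methylbenzoate; 3 N-methoxy-N-methylhexanamide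
Product: 13 3,5-dimethylbenzyl 2-methoxy-6-(2-oxoheptyl)benzoate, via benzylic lithium species 11 (not isolated), via tetrahedral lithium adduct 12 (not isolated)
Conditions: LiN(iPr)2 (LDA, 1.3 equiv), THF, −78 °C; 3 (1.3 equiv), −78 → −30 °C; sat. aq NH4Cl
Reagents that add atoms: N-methoxy-N-methylhexanamide 3, CCCCCC(=O)N(C)OC
Why: Lateral lithiation and Weinreb ketone synthesis as in step 2, the ring methyl group being far more acidic than the OCH2Ar and xylyl C–H bonds, just as benzyl esters routinely survive enolisation by this base at −78 °C.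

Step 7
Reactants: 13 3,5-dimethylbenzyl 2-methoxy-6-(2-oxoheptyl)benzoate
Product: 14 3,5-dimethylbenzyl 2-methoxy-6-[(2-pentyl-1,3-dioxolan-2-yl)methyl]benzoate
Conditions: TMSOCH2CH2OTMS (2 equiv), TMSOTf (10 mol %), CH2Cl2, −78 → −20 °C; pyridine, aq NaHCO3
Reagents that add atoms: 1,2-bis(trimethylsilyloxy)ethane, C[Si](C)(C)OCCO[Si](C)(C)C
Why: Noyori ketalisation masks the enolisable, reducible ketone before boron and copper chemistry, and the meta-methyl groups give the ester no extra tendency to ionise under catalytic silyl triflate.

Step 8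
Reactants: 14 3,5-dimethylbenzyl 2-methoxy-6-[(2-pentyl-1,3-dioxolan-2-yl)methyl]benzoate; 15 bis(pinacolato)diboron
Product: 16 3,5-dimethylbenzyl 2-methoxy-6-[(2-pentyl-1,3-dioxolan-2-yl)methyl]-4-(4,4,5,5-tetramethyl-1,3,2-dioxaborolan-2-yl)benzoate
Conditions: [Ir(OMe)(cod)]2 (1.5 mol %), 4,4'-di-tert-butyl-2,2'-bipyridine (3 mol %), 15 (1.0 equiv), THF, 80 °C
Reagents that add atoms: bis(pinacolato)diboron 15, CC1(C)OB(OC1(C)C)B1OC(C)(C)C(C)(C)O1
Why: Sterically governed iridium-catalysed aromatic C–H borylation, in which C3–H is shielded by the methoxy group, C5–H by the side chain and every hydrogen of the ester ring by two neighbours, so that only C4–H can reach the crowded iridium trisboryl centre while ester and ketal are spectators.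

Step 9
Reactants: 16 the pinacol boronate of step 8
Product: 17 {4-[(3,5-dimethylbenzyloxy)carbonyl]-3-methoxy-5-[(2-pentyl-1,3-dioxolan-2-yl)methyl]phenyl}boronic acid
Conditions: NaIO4 (3 equiv), NH4OAc (3 equiv), acetone/H2O, rt
Reagents that add atoms: water, O
Why: Periodate glycol cleavage destroys the pinacol released in the hydrolysis equilibrium and so drives the boronate to the boronic acid at nearly neutral pH, where the dioxolane and the hindered ester should persist.

**Union and endgame**

Step 10
Reactants: 8 2,4-bis(benzyloxy)-6-[(2-pentyl-1,3-dioxolan-2-yl)methyl]benzoic acid; 17 ring B boronic acid (1.5 equiv)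
Product: 18 fully protected depside, 4-[(3,5-dimethylbenzyloxy)carbonyl]-3-methoxy-5-[(2-pentyl-1,3-dioxolan-2-yl)methyl]phenyl 2,4-bis(benzyloxy)-6-[(2-pentyl-1,3-dioxolan-2-yl)methyl]benzoate
Conditions: Cu(OTf)2 (0.4 equiv), urea (1 equiv), 2,6-lutidine (1 equiv), 4 Å MS, EtOAc, air, 60 °C
Reagents that add atoms: none
Why: The carboxylate of 8 binds divalent copper, the aryl group of 17 passes from boron to copper, a second divalent copper or oxygen lifts the aryl copper carboxylate to the trivalent state, reductive elimination forges the O–C4 bond, and air returns monovalent copper to the cycle. This is the Chan–Lam coupling in its known variant that joins carboxylic acids and arylboronic acids to aryl esters, and the triflate salt is chosen because it brings no rival carboxylate such as acetate that could be arylated instead. No ring is closed and no stereocentre is made. The step needs chemoselective arylation of the carboxyl oxygen, which is secured because that is the only O–H in either partner: the ring A phenols are benzyl ethers, the ring B carboxyl is an ester, and both ArCH2 ketones, otherwise prone to copper and air oxidation, are dioxolanes. Site selectivity is built in, since the bond forms ipso at the boron-bearing carbon, which has no ortho substituent and should transmetalate readily, while the reacting oxygen of 8 lies outside the pocket of C2–OBn and the C6 chain that slows acyl substitution. 2,6-Lutidine and sieves hold back the triflic acid and water that could open the ketals, and a ketal lost here would fall in step 11 anyway.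

Step 11
Reactants: 18 fully protected depside
Product: 19 4-[(3,5-dimethylbenzyloxy)carbonyl]-3-methoxy-5-(2-oxoheptyl)phenyl 2,4-bis(benzyloxy)-6-(2-oxoheptyl)benzoate
Conditions: 1 M aq HCl, THF, rt
Reagents that add atoms: water, O
Why: Acid-catalysed ketal hydrolysis at room temperature, mild enough for the aryl ester, the benzyl ethers and the benzyl-type ester, and run while the ring B carboxyl is still esterified so that no free keto acid can dehydrate to an isocoumarin.

Step 12
Reactants: 19 the diketone of step 11
Product: 20 arthonioic acid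
Conditions: H2 (1 atm), 10% Pd/C, EtOAc, rt
Reagents that add atoms: none
Why: Catalytic hydrogenolysis of three benzylic C–O bonds under neutral conditions in a non-nucleophilic solvent, which should leave the depside ester, the methyl ether and the two non-conjugated ketones untouched.

**Compound list**

1 | methyl orsellinate | COC(=O)c1c(C)cc(O)cc1O | starting material
2 | methyl 2,4-bis(benzyloxy)-6-methylbenzoate | COC(=O)c1c(C)cc(OCc2ccccc2)cc1OCc1ccccc1 | intermediate
3 | N-methoxy-N-methylhexanamide | CCCCCC(=O)N(C)OC | starting material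
4 | benzylic lithium species from 2 | [Li]Cc1cc(OCc2ccccc2)cc(OCc2ccccc2)c1C(=O)OC | intermediate
5 | tetrahedral lithium adduct of 4 and 3 (racemic, transient) | CCCCCC(O[Li])(Cc1cc(OCc2ccccc2)cc(OCc2ccccc2)c1C(=O)OC)N(C)OC | intermediate
6 | methyl 2,4-bis(benzyloxy)-6-(2-oxoheptyl)benzoate | CCCCCC(=O)Cc1cc(OCc2ccccc2)cc(OCc2ccccc2)c1C(=O)OC | intermediate
7 | methyl 2,4-bis(benzyloxy)-6-[(2-pentyl-1,3-dioxolan-2-yl)methyl]benzoate | CCCCCC1(OCCO1)Cc1cc(OCc2ccccc2)cc(OCc2ccccc2)c1C(=O)OC | intermediate
8 | 2,4-bis(benzyloxy)-6-[(2-pentyl-1,3-dioxolan-2-yl)methyl]benzoic acid | CCCCCC1(OCCO1)Cc1cc(OCc2ccccc2)cc(OCc2ccccc2)c1C(=O)O | intermediate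
9 | 2-methoxy-6-methylbenzoic acid | COc1cccc(C)c1C(=O)O | starting material
10 | 3,5-dimethylbenzyl 2-methoxy-6-methylbenzoate | COc1cccc(C)c1C(=O)OCc1cc(C)cc(C)c1 | intermediate
11 | benzylic lithium species from 10 | [Li]Cc1cccc(OC)c1C(=O)OCc1cc(C)cc(C)c1 | intermediate
12 | tetrahedral lithium adduct of 11 and 3 (racemic, transient) | CCCCCC(O[Li])(Cc1cccc(OC)c1C(=O)OCc1cc(C)cc(C)c1)N(C)OC | intermediate
13 | 3,5-dimethylbenzyl 2-methoxy-6-(2-oxoheptyl)benzoate | CCCCCC(=O)Cc1cccc(OC)c1C(=O)OCc1cc(C)cc(C)c1 | intermediate
14 | 3,5-dimethylbenzyl 2-methoxy-6-[(2-pentyl-1,3-dioxolan-2-yl)methyl]benzoate | CCCCCC1(OCCO1)Cc1cccc(OC)c1C(=O)OCc1cc(C)cc(C)c1 | intermediate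
15 | bis(pinacolato)diboron | CC1(C)OB(OC1(C)C)B1OC(C)(C)C(C)(C)O1 | starting material
16 | 3,5-dimethylbenzyl 2-methoxy-6-[(2-pentyl-1,3-dioxolan-2-yl)methyl]-4-(4,4,5,5-tetramethyl-1,3,2-dioxaborolan-2-yl)benzoate | CCCCCC1(OCCO1)Cc1cc(B2OC(C)(C)C(C)(C)O2)cc(OC)c1C(=O)OCc1cc(C)cc(C)c1 | intermediate
17 | {4-[(3,5-dimethylbenzyloxy)carbonyl]-3-methoxy-5-[(2-pentyl-1,3-dioxolan-2-yl)methyl]phenyl}boronic acid | CCCCCC1(OCCO1)Cc1cc(B(O)O)cc(OC)c1C(=O)OCc1cc(C)cc(C)c1 | intermediate
18 | fully protected depside (two benzyl ethers, two dioxolanes, 3,5-dimethylbenzyl ester) | CCCCCC1(OCCO1)Cc1cc(OCc2ccccc2)cc(OCc2ccccc2)c1C(=O)Oc1cc(CC2(CCCCC)OCCO2)c(C(=O)OCc2cc(C)cc(C)c2)c(OC)c1 | intermediate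
19 | diketone depside (two benzyl ethers, 3,5-dimethylbenzyl ester) | CCCCCC(=O)Cc1cc(OCc2ccccc2)cc(OCc2ccccc2)c1C(=O)Oc1cc(CC(=O)CCCCC)c(C(=O)OCc2cc(C)cc(C)c2)c(OC)c1 | intermediate
20 | arthonioic acid | CCCCCC(=O)Cc1cc(O)cc(O)c1C(=O)Oc1cc(CC(=O)CCCCC)c(C(=O)O)c(OC)c1 | target

**Step count**

Total step count: 12.
Longest linear sequence: 8 steps (steps 5 to 12, from 9). The ring A branch contributes 4 steps in parallel.

**Steps most likely to fail**

Step 10. Aryl transfer to the crowded copper carboxylate, or the reductive elimination from it, may be slow. Oxidation of the boronic acid, protodeboronation, biaryl formation or Lewis acid opening of the ketals could then outrun ester formation. The fallback sets out from 17 and moves bond formation to the acyl carbon. Oxidation with H2O2 and NaHCO3 in THF/water should give the phenol 3,5-dimethylbenzyl 4-hydroxy-2-methoxy-6-[(2-pentyl-1,3-dioxolan-2-yl)methyl]benzoate F1. This phenol is then acylated by acid 8 under carbodiimide activation (DCC, catalytic DMAP, toluene, rt), the classical depside esterification. The fallback rejoins the route at 18.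

Step 6 (step 2 shares the same hazards). The benzylic anion may be quenched by proton transfer from the α-methylene of the amide, may condense with the ester of a second molecule, or metalation may stray to the OCH2Ar group. The fallback sets out from 9 and removes the electrophilic ester from the anion. Two equivalents of LiN(iPr)2 in THF at −78 °C should convert the free acid into the dilithio dianion of 2-methoxy-6-methylbenzoic acid F2. Acylation with 3 and a mildly acidic quench gives 2-methoxy-6-(2-oxoheptyl)benzoic acid F3. Its carboxylate is alkylated with 3,5-dimethylbenzyl bromide and KHCO3 in DMF. The fallback rejoins the route at 13.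

Step 9. Removal of pinacol may stall at the hydrolysis equilibrium, or long exposure to the aqueous oxidant may cost a ketal or the C–B bond. The fallback sets out from 16 and goes through a crystalline salt instead of an oxidative cleavage. KHF2 in aqueous methanol should give potassium {4-[(3,5-dimethylbenzyloxy)carbonyl]-3-methoxy-5-[(2-pentyl-1,3-dioxolan-2-yl)methyl]phenyl}trifluoroborate F4, freed of pinacol by trituration. LiOH in aqueous acetonitrile, followed by an NH4Cl work-up, then hydrolyses it. The fallback rejoins the route at 17.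

**Further compounds**

F1 | step 10 | 3,5-dimethylbenzyl 4-hydroxy-2-methoxy-6-[(2-pentyl-1,3-dioxolan-2-yl)methyl]benzoate | CCCCCC1(OCCO1)Cc1cc(O)cc(OC)c1C(=O)OCc1cc(C)cc(C)c1
F2 | step 6 | dilithio dianion of 2-methoxy-6-methylbenzoic acid | [Li]Cc1cccc(OC)c1C(=O)O[Li]
F3 | step 6 | 2-methoxy-6-(2-oxoheptyl)benzoic acid | CCCCCC(=O)Cc1cccc(OC)c1C(=O)O
F4 | step 9 | potassium {4-[(3,5-dimethylbenzyloxy)carbonyl]-3-methoxy-5-[(2-pentyl-1,3-dioxolan-2-yl)methyl]phenyl}trifluoroborate | [K+].CCCCCC1(OCCO1)Cc1cc([B-](F)(F)F)cc(OC)c1C(=O)OCc1cc(C)cc(C)c1
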